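The numbers come from no measurement, and the outcome is calculated.

- We come to these flasks from a neighbour, the same charge held at 25 °C, and we keep its outcome for the end; here are the flasks, the steps and what is asked.

| flask | starting material | second substrate | protic impurity | free enzyme | temperature | time |
|---|---|---|---|---|---|---|
| gamma | 45 mM | 2.00 equiv | 0.900 mM | 0.0018 mol% | 60 °C | 5.0 d |
| theta | 45 mM | 2.00 equiv | 0.900 mM | 0.0018 mol% | 0 °C | 5.0 d |
| epsilon | 45 mM | 2.00 equiv | 0.900 mM | 0.0018 mol% | 30 °C | 5.0 d |

    free enzyme → unfolded enzyme (k1 = 0.00271 h⁻¹, Ea1 = 205 kJ mol⁻¹)
    starting material + free enzyme ⇌ complex A (K2 = 16 M⁻¹, k2 = 2.34 × 10⁵ M⁻¹ h⁻¹, Ea2 = 42.0 kJ mol⁻¹, ΔH2 = 7.00 kJ mol⁻¹)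
    complex A → free enzyme + target (k3 = 1550 h⁻¹, Ea3 = 67.0 kJ mol⁻¹)
    second substrate + free enzyme ⇌ complex B (K4 = 22.2 M⁻¹, k4 = 1.97 × 10⁶ M⁻¹ h⁻¹, Ea4 = 47.0 kJ mol⁻¹, ΔH4 = −9.00 kJ mol⁻¹)
    complex B → free enzyme + second product (k5 = 321 h⁻¹, Ea5 = 90.0 kJ mol⁻¹)
    starting material + free enzyme → spent catalyst (k6 = 1.21 M⁻¹ h⁻¹, Ea6 = 79.0 kJ mol⁻¹)
    second substrate + protic impurity → quenched substrate (k7 = 30.8 M⁻¹ h⁻¹, Ea7 = 44.0 kJ mol⁻¹)
    (constants at 30 °C)

- at 30 °C the constants are as listed, elsewhere as the activation energies and enthalpies make them

- the flask with the highest amount of target, in percent of the starting material charged ("all alike" if they lie within 1.5 percentage points) (gamma / theta / epsilon / all alike)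
- final target, as a percentage of the starting material charged, in gamma
- final target, as a percentage of the starting material charged, in theta
- final target, as a percentage of the starting material charged, in epsilon

- The bench rule says that an unfinished flask wants more time or more heat, and this amounts to a straight line: target grows as the starting rate multiplied by the time.
- To test that rule we hold c(starting material) and c(second substrate) at their charges. In epsilon, free enzyme makes target with the forward rate constant of step 2 multiplied by the share of complex A that goes on instead of falling back, which gives 22400 M⁻¹ h⁻¹.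
- The same free enzyme is lost to spent catalyst and unfolded enzyme at 0.0572 h⁻¹ in epsilon, and the step to spent catalyst is the faster of the two.
- Making over loss, multiplied by c(starting material) and the loading of 0.0018 mol%, gives 31.8% of the charged starting material for epsilon. This is the enzyme budget: the target a charge of enzyme makes before it is lost, a turnover ceiling.
- The clock needs one more thing, because complex B, the resting state, holds more enzyme than stays free, and bound enzyme is not lost. Dividing the loss by that spread of forms and multiplying by the time gives the clock ratio, the elapsed time in enzyme lives, which is 1.84 in epsilon.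
- The straight line equals budget times clock ratio, and its border stands where the ratio reaches one. Epsilon is past it, so the line's 58.5% is void, and we take the budget times one minus the exponential of minus the ratio: 26.8%.
- Theta, at 0 °C, has a larger budget than epsilon, 44.7%, but its clock ratio is 0.0466. It stays on the straight line, and we reckon 2.03%.
- Gamma, at 60 °C, sees unfolding outrun the step to spent catalyst, so its budget is smaller than that of epsilon, 4.22%. Its clock ratio is 179, so the budget is what we expect to find: 4.22%.
- Our choice is therefore epsilon.
- The forecast also names epsilon, with 4.2% in gamma, 2% in theta and 25.7% in epsilon, on the ground that in epsilon “the enzyme is mainly lost to the suicide step with starting material”. Our epsilon figure stands above the forecast's.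
- The flasks give 4.15% in gamma, 2.04% in theta and 25.7% in epsilon, which holds more target than the other two. Left for 50.0 d, epsilon holds 31.5% of target, below its budget of 31.8%, with 94.4% of the enzyme as spent catalyst. For the neighbour at 25 °C the budget is 34.4% and the clock ratio 1.04, which reckons to 22.2%; that flask ends at 21.3%.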